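The bond on which everything rests lies in the seven-membered ring, between the sp2 carbon that carries the exocyclic methylene (C10) and the neighbouring ring CH2 (C9). The key step exploits that C10 is an alkene carbon and that C8–C9 is an unsubstituted two-carbon bridge to C7: C10 becomes an alkenyl bromide and C8=C9 a terminal vinyl group. One-pot 9-BBN hydroboration and intramolecular B-alkyl Suzuki–Miyaura coupling then closes the cycloheptane onto the trans-disubstituted cyclopentene and installs the methylene, as the last, protecting-group-free step. Its precursor is an open-chain homoallylic alcohol made by anti-selective allylboration of a 1-bromovinyl cyclopentene aldehyde with a linalool-derived oxolane allylboronate.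

Key step: step 11

Remark on numbering: C1 and C5 are the ring-fusion carbons (C1 next to C10); C2–C4 complete the cyclopentene (methyl on C4); C6 is the carbinol carbon; C7 carries the oxolane; C8 and C9 are the ring CH2 groups; C10 bears the methylene C18; C11 (quaternary) and C14 (CH) are the oxolane stereocentres.
Assumption: (S)-(+)-linalool of high enantiomeric purity is taken as purchasable; diastereomers arising from its optical impurity are removed by chromatography at compound 15.

Step 1
Reactants: 1 methacrolein; 2 nitromethane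
Product: 4 (E)-3-methyl-1-nitrobuta-1,3-diene, via nitro alcohol 3 (not isolated)
Conditions: t-BuOK (5 mol%), THF, 0 °C; then Et3N, MsCl, 0 °C, same flask; diene used at once as a cold solution
Reagents that add atoms: none
Why: Henry (nitroaldol) addition to the aldehyde carbonyl under kinetic control followed by E1cB elimination of the mesylate should give the E-nitroalkene, with no stereocentre involved.

Step 2
Reactants: 5 pent-4-enal; 4 (E)-3-methyl-1-nitrobuta-1,3-diene
Product: 6 (2R,3S)-4-methyl-3-(nitromethyl)-2-(prop-2-en-1-yl)pent-4-enal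
Conditions: (S)-α,α-diphenylprolinol trimethylsilyl ether (10 mol%), PhCO2H (10 mol%), toluene, 0 °C
Reagents that add atoms: none
Why: Enamine-mediated organocatalytic Michael addition (Hayashi–Jørgensen catalyst), in which the E-enamine of 5, shielded on one face by the diarylsilyloxymethyl group, adds 1,4 to the nitroalkene through an acyclic synclinal transition state and so sets C5 (S) and C1 (R) in a syn relationship.

Step 3
Reactants: 6 (2R,3S)-4-methyl-3-(nitromethyl)-2-(prop-2-en-1-yl)pent-4-enal
Product: 7 (1R,2S)-3-methyl-2-(nitromethyl)cyclopent-3-ene-1-carbaldehyde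
Conditions: second-generation Grubbs catalyst RuCl2(=CHPh)(H2IMes)(PCy3) (2 mol%), CH2Cl2 (0.02 M), 40 °C
Reagents that add atoms: none
Why: Ring-closing olefin metathesis of the allyl and isopropenyl groups should give the trisubstituted C3=C4 cyclopentene with loss of ethylene; the syn adduct becomes the trans-1,2-disubstituted ring, which is also the thermodynamically preferred arrangement at the epimerisable C1.

Step 4
Reactants: 7 (1R,2S)-3-methyl-2-(nitromethyl)cyclopent-3-ene-1-carbaldehyde
Product: 8 (4R,5S)-4-ethynyl-1-methyl-5-(nitromethyl)cyclopent-1-ene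
Conditions: Ohira–Bestmann reagent, K2CO3, MeOH, 0 °C to rt
Reagents that add atoms: dimethyl (1-diazo-2-oxopropyl)phosphonate, COP(=O)(OC)C(=[N+]=[N-])C(C)=O
Why: Seyferth–Gilbert homologation with the Ohira–Bestmann reagent should convert the aldehyde into the terminal alkyne (C10≡C18) under mild carbonate conditions; any epimerisation at C1 beforehand converges on the wanted trans isomer, and C5 is not acidic.

Step 5
Reactants: 8 (4R,5S)-4-ethynyl-1-methyl-5-(nitromethyl)cyclopent-1-ene
Product: 10 (4R,5S)-4-(1-bromoethenyl)-1-methyl-5-(nitromethyl)cyclopent-1-ene, via bromoboration adduct 9 (not isolated)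
Conditions: B-bromo-9-BBN (1.2 equiv), CH2Cl2, 0 °C; then AcOH, 0 °C to rt
Reagents that add atoms: B-bromo-9-borabicyclo[3.3.1]nonane, BrB1C2CCCC1CCC2
Why: Syn-bromoboration of the terminal alkyne places bromine on the internal carbon and boron on the terminal one, and protonolysis of the alkenyl–boron bond with acetic acid should leave the 2-bromo-1-alkene; the ring alkene is not haloborated.

Step 6
Reactants: 10 (4R,5S)-4-(1-bromoethenyl)-1-methyl-5-(nitromethyl)cyclopent-1-ene
Product: 12 (1S,5R)-5-(1-bromoethenyl)-2-methylcyclopent-2-ene-1-carbaldehyde, via sodium nitronate 11 (not isolated)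
Conditions: NaOMe (1.1 equiv), MeOH, 0 °C; then aq. TiCl3 (4 equiv), NH4OAc buffer (pH 5–6), THF, 0 °C to rt; aldehyde used crude in step 10
Reagents that add atoms: water, O
Why: Reductive Nef reaction, in which the nitronate is reduced by aqueous TiCl3 to the imine that hydrolyses to the aldehyde; the buffered, near-neutral medium is chosen to keep the epimerisable, deconjugated C5 centre intact.

Step 7
Reactants: 13 (S)-(+)-linalool
Product: 15 2-[(2R,5S)-5-ethenyl-5-methyloxolan-2-yl]propan-2-ol (cis-furanoid linalool oxide), via epoxylinalool 14 (not isolated)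
Conditions: L-fructose-derived Shi ketone (ent-Shi ketone, 30 mol%), Oxone, K2CO3, Bu4NHSO4, MeCN/CH2(OMe)2/aq. borate buffer, 0 °C; then camphorsulfonic acid (cat.), CH2Cl2, 0 °C, without purification of the epoxide
Reagents that add atoms: potassium peroxymonosulfate (Oxone), OOS(=O)(=O)[O-].[K+]
Why: Shi asymmetric epoxidation selects the electron-rich trisubstituted alkene and one of its faces (reagent control) to give the (6S)-epoxide, which the tertiary hydroxyl opens 5-exo with inversion under acid catalysis, setting C14 as R, cis to the vinyl group.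

Step 8
Reactants: 15 2-[(2R,5S)-5-ethenyl-5-methyloxolan-2-yl]propan-2-ol
Product: 16 2-[(2R,5S)-5-ethenyl-5-methyloxolan-2-yl]propan-2-yl acetate
Conditions: Ac2O, DMAP, Et3N, CH2Cl2, 40 °C
Reagents that add atoms: acetic anhydride, CC(=O)OC(C)=O
Why: DMAP-catalysed acylation (Steglich-type) of the only hydroxyl group, with forcing conditions because it is tertiary; no stereocentre is touched.

Step 9
Reactants: 16 2-[(2R,5S)-5-ethenyl-5-methyloxolan-2-yl]propan-2-yl acetate; 17 allylboronic acid pinacol ester
Product: 18 2-[(2R,5S)-5-methyl-5-[(1E)-3-(4,4,5,5-tetramethyl-1,3,2-dioxaborolan-2-yl)prop-1-en-1-yl]oxolan-2-yl]propan-2-yl acetate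
Conditions: second-generation Hoveyda–Grubbs catalyst RuCl2(=CH-C6H4-2-OiPr)(H2IMes) (5 mol%), 17 (3 equiv), CH2Cl2, 40 °C
Reagents that add atoms: none
Why: Olefin cross-metathesis between the hindered vinyl group of 16, which cannot homodimerise, and the unhindered partner 17; the quaternary allylic carbon should enforce the E geometry.

Step 10
Reactants: 12 (1S,5R)-5-(1-bromoethenyl)-2-methylcyclopent-2-ene-1-carbaldehyde; 18 the (E)-allylboronate
Product: 20 2-[(2R,5S)-5-[(1S,2R)-1-[(1S,5R)-5-(1-bromoethenyl)-2-methylcyclopent-2-en-1-yl]-1-hydroxybut-3-en-2-yl]-5-methyloxolan-2-yl]propan-2-yl acetate, via pinacol borate 19 (not isolated)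
Conditions: (R)-TRIP ((R)-3,3'-bis(2,4,6-triisopropylphenyl)-1,1'-binaphthyl-2,2'-diyl hydrogen phosphate, 10 mol%), 4 Å MS, toluene, −30 °C to rt; aq. NaHCO3 work-up
Reagents that add atoms: none
Why: Brønsted acid-catalysed allylboration through a closed chair transition state, in which the E geometry of 18 gives the anti C6/C7 relationship and (R)-TRIP is expected to steer the allyl unit to the Re face of the aldehyde, making C6 S and thereby C7 R, with C5 and C11 acting only as secondary (Felkin-type) control elements.

Step 11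
Reactants: 20 the bromo-diene homoallylic alcohol
Product: 22 2-[(2R,5S)-5-[(3aS,4S,5R,8aR)-4-hydroxy-3-methyl-8-methylidene-1,3a,4,5,6,7,8,8a-octahydroazulen-5-yl]-5-methyloxolan-2-yl]propan-2-yl acetate (target), via alkylborane 21 (not isolated)
Conditions: 9-BBN (2.5 equiv), THF, 0 °C to rt; then slow addition to Pd(dppf)Cl2 (10 mol%), AsPh3 (20 mol%), Cs2CO3 (3 equiv), DMF/THF/H2O, 50 °C, final concentration about 0.003 M
Reagents that add atoms: none
Why: 9-BBN adds anti-Markovnikov and chemoselectively to the monosubstituted C8=C9 vinyl group (the trisubstituted ring alkene and the bromoalkene react far more slowly), giving the primary C9 alkylborane; oxidative addition of zerovalent palladium into the C10–Br bond, base-assisted transmetalation of the B-alkyl group and reductive elimination then form the C9–C10 bond. The closest known reaction type is the hydroboration/intramolecular B-alkyl Suzuki–Miyaura cyclisation of halo-dienes to exo-methylene cycloalkanes. The seven-membered ring closes by C(sp3)–C(sp2) reductive elimination from an eight-membered palladacycle, formally a 7-exo closure onto the alkenyl carbon. No stereocentre is created, and the six existing ones are untouched because neither C9 nor C10 is stereogenic and the mild carbonate base does not epimerise C5 or cleave the tertiary acetate. The step needs ring closure to outrun intermolecular coupling and protodeboronation; high dilution with slow addition, the trans-1,2 arrangement on the cyclopentene and the cis C6/C7 substituents, which hold C9 near C10, should secure this. The hydroxyl may be borinated transiently and is released in the aqueous base.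

Compound list
1 | methacrolein (2-methylprop-2-enal) | C=C(C)C=O | starting material
2 | nitromethane | C[N+](=O)[O-] | starting material
3 | 3-methyl-1-nitrobut-3-en-2-ol (racemic) | C=C(C)C(O)C[N+](=O)[O-] | intermediate
4 | (E)-3-methyl-1-nitrobuta-1,3-diene | C=C(C)/C=C/[N+](=O)[O-] | intermediate
5 | pent-4-enal | C=CCCC=O | starting material
6 | (2R,3S)-4-methyl-3-(nitromethyl)-2-(prop-2-en-1-yl)pent-4-enal | O=C[C@H](CC=C)[C@@H](C(C)=C)C[N+](=O)[O-] | intermediate
7 | (1R,2S)-3-methyl-2-(nitromethyl)cyclopent-3-ene-1-carbaldehyde | O=C[C@@H]1CC=C(C)[C@H]1C[N+](=O)[O-] | intermediate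
8 | (4R,5S)-4-ethynyl-1-methyl-5-(nitromethyl)cyclopent-1-ene | C#C[C@@H]1CC=C(C)[C@H]1C[N+](=O)[O-] | intermediate
9 | (Z)-2-bromo-1-alkenyl-9-BBN adduct of 8 (B and Br cis) | Br/C(=C\B1C2CCCC1CCC2)[C@@H]3CC=C(C)[C@H]3C[N+](=O)[O-] | intermediate
10 | (4R,5S)-4-(1-bromoethenyl)-1-methyl-5-(nitromethyl)cyclopent-1-ene | C=C(Br)[C@@H]1CC=C(C)[C@H]1C[N+](=O)[O-] | intermediate
11 | sodium nitronate of 10 | C=C(Br)[C@@H]1CC=C(C)[C@H]1C=[N+]([O-])[O-].[Na+] | intermediate
12 | (1S,5R)-5-(1-bromoethenyl)-2-methylcyclopent-2-ene-1-carbaldehyde | C=C(Br)[C@@H]1CC=C(C)[C@H]1C=O | intermediate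
13 | (S)-(+)-linalool | C=C[C@@](C)(O)CCC=C(C)C | starting material
14 | (3S)-5-[(2S)-3,3-dimethyloxiran-2-yl]-3-methylpent-1-en-3-ol | C=C[C@@](C)(O)CC[C@@H]1OC1(C)C | intermediate
15 | 2-[(2R,5S)-5-ethenyl-5-methyloxolan-2-yl]propan-2-ol | C=C[C@]1(C)CC[C@H](C(C)(C)O)O1 | intermediate
16 | 2-[(2R,5S)-5-ethenyl-5-methyloxolan-2-yl]propan-2-yl acetate | C=C[C@]1(C)CC[C@H](C(C)(C)OC(C)=O)O1 | intermediate
17 | allylboronic acid pinacol ester | C=CCB1OC(C)(C)C(C)(C)O1 | starting material
18 | 2-[(2R,5S)-5-methyl-5-[(1E)-3-(4,4,5,5-tetramethyl-1,3,2-dioxaborolan-2-yl)prop-1-en-1-yl]oxolan-2-yl]propan-2-yl acetate | CC1(C)OB(C/C=C/[C@]2(C)CC[C@H](C(C)(C)OC(C)=O)O2)OC1(C)C | intermediate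
19 | pinacol borate ester of 20 (O–B(pin) on C6) | C=C(Br)[C@@H]1CC=C(C)[C@H]1[C@H](OB2OC(C)(C)C(C)(C)O2)[C@@H](C=C)[C@]3(C)CC[C@H](C(C)(C)OC(C)=O)O3 | intermediate
20 | 2-[(2R,5S)-5-[(1S,2R)-1-[(1S,5R)-5-(1-bromoethenyl)-2-methylcyclopent-2-en-1-yl]-1-hydroxybut-3-en-2-yl]-5-methyloxolan-2-yl]propan-2-yl acetate | C=C(Br)[C@@H]1CC=C(C)[C@H]1[C@H](O)[C@@H](C=C)[C@]2(C)CC[C@H](C(C)(C)OC(C)=O)O2 | intermediate
21 | B-alkyl-9-BBN adduct of 20 (boron on C9) | C=C(Br)[C@@H]1CC=C(C)[C@H]1[C@H](O)[C@@H](CCB2C3CCCC2CCC3)[C@]4(C)CC[C@H](C(C)(C)OC(C)=O)O4 | intermediate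
22 | 2-[(2R,5S)-5-[(3aS,4S,5R,8aR)-4-hydroxy-3-methyl-8-methylidene-1,3a,4,5,6,7,8,8a-octahydroazulen-5-yl]-5-methyloxolan-2-yl]propan-2-yl acetate | C=C1CC[C@@H]([C@]2(C)CC[C@H](C(C)(C)OC(C)=O)O2)[C@@H](O)[C@@H]2C(C)=CC[C@@H]12 | target

Total step count: 11. Longest linear sequence: 8 steps (steps 1, 2, 3, 4, 5, 6, 10, 11).

Steps most likely to fail

Step 11. Intermolecular coupling, protodeboronation of the alkylborane or reduction of the alkenyl bromide may outrun closure of the seven-membered ring. The fallback makes the same bond by a nickel-catalysed reductive cross-electrophile cyclisation and sets out from 20. The C6 hydroxyl is silylated (Et3SiOTf, 2,6-lutidine) to give the triethylsilyl ether F1, which also blocks oxolane formation later. Hydroboration–oxidation of the vinyl group (9-BBN; NaBO3) gives the primary alcohol F2, and I2/PPh3/imidazole converts it into the primary iodide F3. NiBr2(dme), 4,4'-di-tert-butyl-2,2'-bipyridine and Mn powder in DMA at high dilution then couple the C9 iodide with the C10 alkenyl bromide to give the silyl ether of the target F4. HF·pyridine returns to 22.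

Step 10. The catalyst, the α-stereocentre of the aldehyde and the C11 centre of the boronate may not all favour the same face, which would erode facial selectivity; the acid may also epimerise the aldehyde. The fallback is a chromium-mediated Nozaki–Hiyama allylation and sets out from 16. Cross-metathesis with allyl bromide (same ruthenium catalyst) gives the (E)-allylic bromide F5. With CrCl2 in THF it adds to aldehyde 12 through an anti-selective chair transition state under Felkin control, without a Brønsted acid, and rejoins the route at 20; the alkenyl bromide is inert in the absence of a nickel co-catalyst.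

Step 6. Unmasking the aldehyde may be accompanied by epimerisation at C5, migration of the ring double bond into conjugation, or incomplete hydrolysis of the imine. The fallback detours through the acid oxidation state and sets out from 10. NaNO2/AcOH/DMSO at 35 °C oxidises the nitro group to the configurationally more robust carboxylic acid F6. LiAlH4 (Et2O, 0 °C) reduces it to the primary alcohol F7, and Dess–Martin periodinane with NaHCO3 oxidises this under neutral conditions to 12 immediately before step 10.

Further compounds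
F1 | step 11 | 2-[(2R,5S)-5-[(1S,2R)-1-[(1S,5R)-5-(1-bromoethenyl)-2-methylcyclopent-2-en-1-yl]-1-(triethylsilyloxy)but-3-en-2-yl]-5-methyloxolan-2-yl]propan-2-yl acetate | C=C(Br)[C@@H]1CC=C(C)[C@H]1[C@H](O[Si](CC)(CC)CC)[C@@H](C=C)[C@]2(C)CC[C@H](C(C)(C)OC(C)=O)O2
F2 | step 11 | 2-[(2R,5S)-5-[(1S,2R)-1-[(1S,5R)-5-(1-bromoethenyl)-2-methylcyclopent-2-en-1-yl]-4-hydroxy-1-(triethylsilyloxy)butan-2-yl]-5-methyloxolan-2-yl]propan-2-yl acetate | C=C(Br)[C@@H]1CC=C(C)[C@H]1[C@H](O[Si](CC)(CC)CC)[C@@H](CCO)[C@]2(C)CC[C@H](C(C)(C)OC(C)=O)O2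
F3 | step 11 | 2-[(2R,5S)-5-[(1S,2R)-1-[(1S,5R)-5-(1-bromoethenyl)-2-methylcyclopent-2-en-1-yl]-4-iodo-1-(triethylsilyloxy)butan-2-yl]-5-methyloxolan-2-yl]propan-2-yl acetate | C=C(Br)[C@@H]1CC=C(C)[C@H]1[C@H](O[Si](CC)(CC)CC)[C@@H](CCI)[C@]2(C)CC[C@H](C(C)(C)OC(C)=O)O2
F4 | step 11 | C6 triethylsilyl ether of 22 | C=C1CC[C@@H]([C@]2(C)CC[C@H](C(C)(C)OC(C)=O)O2)[C@@H](O[Si](CC)(CC)CC)[C@@H]2C(C)=CC[C@@H]12
F5 | step 10 | 2-[(2R,5S)-5-[(1E)-3-bromoprop-1-en-1-yl]-5-methyloxolan-2-yl]propan-2-yl acetate | BrC/C=C/[C@]1(C)CC[C@H](C(C)(C)OC(C)=O)O1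
F6 | step 6 | (1S,5R)-5-(1-bromoethenyl)-2-methylcyclopent-2-ene-1-carboxylic acid | C=C(Br)[C@@H]1CC=C(C)[C@H]1C(=O)O
F7 | step 6 | [(1S,5R)-5-(1-bromoethenyl)-2-methylcyclopent-2-en-1-yl]methanol | C=C(Br)[C@@H]1CC=C(C)[C@H]1CO
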